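**Assumption:** the enol drawn (OH on C7, C7=C8) is the tautomer to deliver. Atom labels follow monic acid: C1–C4 and C15 (enoate arm), C5 (ring CH), C6 (C=O), C7, C8, C16 (ring OCH2), C9–C14 and C17 (side chain).

## Retrosynthetic overview

1. Target ⇐ one acid operation on a 7,8-epoxy 6-ketone (epoxy ketone → diosphenol, with the TES ether and tert-butyl ester cleaved).
2. Epoxy ketone ⇐ oxidation of the 7,8-epoxy 6-alcohol; its side chain comes from cross-metathesis of an 8-allyl group with the TES ether of (2S,3R)-3-methylpent-4-en-2-ol (from ethyl (S)-3-hydroxybutanoate by Fráter–Seebach methylation).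
3. Pyranone ⇐ Achmatowicz ring expansion of a 2,4-disubstituted (S)-furyl carbinol, then removal of the anomeric OH, 1,2-reduction and hydroxyl-directed epoxidation.
4. (E)-3-Methyl enoate ⇐ β-keto ester via (Z)-enol phosphate and Me2CuLi; β-keto ester ⇐ key decarboxylative Claisen condensation of the furan acid with the malonic half ester that carries the tert-butyl hexanoate chain.
5. C5 ⇐ Noyori transfer hydrogenation of a furyl β-keto ester (crossed Claisen of the 4-allylfuroate with ethyl acetate). Ring order: the purchased furan is expanded to the only ring of the target (step 11); a transient oxirane is made in step 14 and opened in step 21.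

## Route

Step 1
Reactants: 1 methyl 4-bromofuran-2-carboxylate; 2 2-allyl-4,4,5,5-tetramethyl-1,3,2-dioxaborolane
Product: 3 methyl 4-allylfuran-2-carboxylate
Conditions: Pd(PPh3)4 (5 mol%), CsF (3 equiv), THF, 65 °C
Reagents that add atoms: none
Why: Suzuki–Miyaura coupling of the furyl bromide with the fluoride-activated allylboronate puts the future C9–C10 unit on the furan carbon that becomes C8; no stereocentre is formed.

Step 2
Reactants: 3 methyl 4-allylfuran-2-carboxylate; 4 ethyl acetate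
Product: 5 ethyl 3-(4-allylfuran-2-yl)-3-oxopropanoate
Conditions: LiN(i-Pr)2 (2.3 equiv), EtOAc (2.2 equiv), THF, −78 °C; add 3, −78 → −20 °C; 1 M HCl
Reagents that add atoms: none
Why: Crossed Claisen condensation in which the non-enolisable furoate acylates the ethyl acetate enolate and the product is held as its stabilised enolate until the quench.

Step 3
Reactants: 5 ethyl 3-(4-allylfuran-2-yl)-3-oxopropanoate
Product: 6 ethyl (3S)-3-(4-allylfuran-2-yl)-3-hydroxypropanoate
Conditions: RuCl(p-cymene)[(S,S)-TsDPEN] (1 mol%), HCO2H/Et3N (5:2), 30 °C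
Reagents that add atoms: none
Why: Noyori asymmetric transfer hydrogenation delivers hydride to the furyl (aryl-type) ketone through the outer-sphere CH/π-controlled transition state, the (S,S)-catalyst giving the (S)-carbinol (future C5) as with other aryl ketones, while the isolated alkene is untouched.

Step 4
Reactants: 6 ethyl (3S)-3-(4-allylfuran-2-yl)-3-hydroxypropanoate
Product: 7 ethyl (3S)-3-(4-allylfuran-2-yl)-3-[(tert-butyldimethylsilyl)oxy]propanoate
Conditions: TBSCl, imidazole, DMF, rt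
Reagents that add atoms: tert-butylchlorodimethylsilane, CC(C)(C)[Si](C)(C)Cl
Why: Silyl ether formation masks the furylic alcohol for the acyl activation, enolate and cuprate steps that follow; the stereocentre is not involved.

Step 5
Reactants: 7 ethyl (3S)-3-(4-allylfuran-2-yl)-3-[(tert-butyldimethylsilyl)oxy]propanoate
Product: 8 (3S)-3-(4-allylfuran-2-yl)-3-[(tert-butyldimethylsilyl)oxy]propanoic acid
Conditions: LiOH·H2O, THF/MeOH/H2O, 0 °C → rt; 1 M HCl to pH 4
Reagents that add atoms: lithium hydroxide, [Li+].[OH-]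
Why: Saponification of the unhindered ethyl ester; the β-silyloxy group is a poor leaving group and the stereocentre is not α to the carbonyl.

Step 6
Reactants: 9 Meldrum's acid (2,2-dimethyl-1,3-dioxane-4,6-dione); 10 tert-butyl 6-hydroxyhexanoate
Product: 11 3-{[6-(tert-butoxy)-6-oxohexyl]oxy}-3-oxopropanoic acid
Conditions: MeCN, 82 °C
Reagents that add atoms: none
Why: Alcoholysis of Meldrum's acid (acyl substitution with loss of acetone) gives the malonic half ester that already carries the C6 ester chain.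

Step 7 (key fragment union)
Reactants: 8 (3S)-3-(4-allylfuran-2-yl)-3-[(tert-butyldimethylsilyl)oxy]propanoic acid; 11 3-{[6-(tert-butoxy)-6-oxohexyl]oxy}-3-oxopropanoic acid
Product: 14 6-(tert-butoxy)-6-oxohexyl (5S)-5-(4-allylfuran-2-yl)-5-[(tert-butyldimethylsilyl)oxy]-3-oxopentanoate, via acyl imidazolide 12 (not isolated), via acylmalonic half ester 13 (not isolated)
Conditions: 8, CDI, THF, rt; then 11, MgCl2, Et3N, MeCN/THF, rt → 40 °C; 1 M HCl
Reagents that add atoms: none
Why: Masamune–Brooks decarboxylative Claisen condensation: the magnesium enolate of the malonic half ester is C-acylated by the acyl imidazolide and the adduct loses CO2 on acidification, which forms the C2–C3 bond and joins the furan and hexanoate fragments without touching C5.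

Step 8
Reactants: 14 6-(tert-butoxy)-6-oxohexyl (5S)-5-(4-allylfuran-2-yl)-5-[(tert-butyldimethylsilyl)oxy]-3-oxopentanoate
Product: 15 6-(tert-butoxy)-6-oxohexyl (2Z,5S)-5-(4-allylfuran-2-yl)-5-[(tert-butyldimethylsilyl)oxy]-3-[(diethoxyphosphoryl)oxy]pent-2-enoate
Conditions: NaH, Et2O, 0 °C; ClP(O)(OEt)2, 0 °C
Reagents that add atoms: diethyl chlorophosphate, CCOP(=O)(Cl)OCC
Why: O-Phosphorylation of the chelated sodium enolate of the β-keto ester gives the (Z)-enol phosphate (first half of the Weiler trisubstituted-olefin synthesis); only the β-keto ester is acidic enough to be deprotonated.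

Step 9
Reactants: 15 the (2Z)-enol phosphate
Product: 16 6-(tert-butoxy)-6-oxohexyl (2E,5S)-5-(4-allylfuran-2-yl)-5-[(tert-butyldimethylsilyl)oxy]-3-methylpent-2-enoate
Conditions: Me2CuLi (from MeLi and CuI), Et2O, −78 → −45 °C; aq. NH4Cl
Reagents that add atoms: lithium dimethylcuprate, [Li+].C[Cu-]C
Why: Gilman cuprate substitution of the enol phosphate proceeds with retention, so the methyl group (C15) ends cis to the ester carbonyl, which is the (E)-enoate of the target; esters, furan and allyl group are inert to the cuprate at this temperature.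

Step 10
Reactants: 16 the (2E,5S)-silyl ether
Product: 17 6-(tert-butoxy)-6-oxohexyl (2E,5S)-5-(4-allylfuran-2-yl)-5-hydroxy-3-methylpent-2-enoate
Conditions: Bu4NF, AcOH, THF, rt
Reagents that add atoms: none
Why: Fluoride-mediated desilylation buffered with acetic acid frees the furyl carbinol; the (E)-geometry prevents lactonisation.

Step 11
Reactants: 17 the (2E,5S)-furyl carbinol
Product: 19 6-(tert-butoxy)-6-oxohexyl (2E)-4-[(2S)-5-allyl-6-hydroxy-3-oxo-3,6-dihydro-2H-pyran-2-yl]-3-methylbut-2-enoate (anomer mixture), via ring-opened cis-enedione 18 (not isolated)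
Conditions: NBS, NaHCO3, NaOAc, THF/H2O (4:1), 0 °C
Reagents that add atoms: water, O
Why: Achmatowicz oxidative ring expansion: the electron-rich furan is oxidised far faster than the terminal alkene or the enoate, and the carbinol oxygen closes onto the unveiled aldehyde to give the pyranone with C5 unchanged (its C–O bond is never broken) and the allyl group on C8.

Step 12
Reactants: 19 the pyranone lactol
Product: 20 6-(tert-butoxy)-6-oxohexyl (2E)-4-[(2S)-5-allyl-3-oxo-3,6-dihydro-2H-pyran-2-yl]-3-methylbut-2-enoate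
Conditions: Et3SiH (5 equiv), TFA (10 equiv), CH2Cl2, −40 °C
Reagents that add atoms: none
Why: Ionic hydrogenation (Kishi-type reductive deoxygenation) of the lactol through its oxocarbenium ion gives the C16 methylene; at −40 °C the tert-butyl ester, the alkenes and the α-alkoxy ketone centre survive.

Step 13
Reactants: 20 the 8-allyl enone
Product: 21 6-(tert-butoxy)-6-oxohexyl (2E)-4-[(2S)-5-allyl-3-hydroxy-3,6-dihydro-2H-pyran-2-yl]-3-methylbut-2-enoate (C6 epimers)
Conditions: NaBH4, CeCl3·7H2O, MeOH, −78 °C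
Reagents that add atoms: none
Why: Luche 1,2-reduction of the enone leaves both esters alone; the new C6 carbinol centre need not be controlled because it is oxidised back in step 20, and C5 is no longer α to a carbonyl during the next steps.

Step 14
Reactants: 21 the allylic alcohol
Product: 22 6-(tert-butoxy)-6-oxohexyl (2E)-4-[(4S)-1-allyl-5-hydroxy-3,7-dioxabicyclo[4.1.0]heptan-4-yl]-3-methylbut-2-enoate (7,8-epoxide syn to the 6-OH)
Conditions: VO(acac)2 (5 mol%), t-BuOOH (decane), CH2Cl2, 0 °C → rt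
Reagents that add atoms: tert-butyl hydroperoxide, CC(C)(C)OO
Why: Hydroxyl-directed vanadium-catalysed epoxidation oxidises only the allylic-alcohol double bond (C7=C8), syn to the hydroxyl, and ignores the terminal alkene and the enoate; the new C7/C8 centres are erased in step 21.

Step 15
Reactants: 23 ethyl (3S)-3-hydroxybutanoate
Product: 24 ethyl (2S,3S)-3-hydroxy-2-methylbutanoate
Conditions: LiN(i-Pr)2 (2.2 equiv), THF, −50 → −20 °C; MeI, −78 → 0 °C; 1 M HCl
Reagents that add atoms: iodomethane, CI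
Why: Fráter–Seebach alkylation: the chelated alkoxide-enolate dianion is methylated anti to the C3 methyl group, which sets C12 (anti, dr about 95:5) relative to the chiral-pool C13 centre.

Step 16
Reactants: 24 ethyl (2S,3S)-3-hydroxy-2-methylbutanoate
Product: 25 ethyl (2S,3S)-2-methyl-3-[(triethylsilyl)oxy]butanoate
Conditions: Et3SiCl, imidazole, CH2Cl2, 0 °C
Reagents that add atoms: chlorotriethylsilane, CC[Si](Cl)(CC)CC
Why: Silylation gives an acid-labile ether that survives hydride, ylide, metathesis and periodinane and falls off in the final acid step.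

Step 17
Reactants: 25 ethyl (2S,3S)-2-methyl-3-[(triethylsilyl)oxy]butanoate
Product: 26 (2S,3S)-2-methyl-3-[(triethylsilyl)oxy]butanal
Conditions: i-Bu2AlH (1.05 equiv), CH2Cl2, −78 °C; aq. potassium sodium tartrate
Reagents that add atoms: none
Why: Partial reduction of the ester stops at the tetrahedral aluminium hemiacetal at −78 °C and releases the aldehyde only on work-up, so the α-centre is not epimerised.

Step 18
Reactants: 26 (2S,3S)-2-methyl-3-[(triethylsilyl)oxy]butanal
Product: 27 triethyl{[(2S,3R)-3-methylpent-4-en-2-yl]oxy}silane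
Conditions: Ph3PCH3Br, KN(SiMe3)2, THF, 0 °C; add 26, −78 → 0 °C
Reagents that add atoms: methyltriphenylphosphonium bromide, C[P+](c1ccccc1)(c1ccccc1)c1ccccc1.[Br-]
Why: Wittig methylenation with the salt-free ylide at low temperature converts the aldehyde to the terminal alkene without touching the α-stereocentre (the descriptor changes to 3R only through the priority rules).

Step 19
Reactants: 22 the 8-allyl epoxy alcohol; 27 triethyl{[(2S,3R)-3-methylpent-4-en-2-yl]oxy}silane
Product: 28 6-(tert-butoxy)-6-oxohexyl (2E)-4-[(4S)-5-hydroxy-1-{(2E,4R,5S)-4-methyl-5-[(triethylsilyl)oxy]hex-2-en-1-yl}-3,7-dioxabicyclo[4.1.0]heptan-4-yl]-3-methylbut-2-enoate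
Conditions: second-generation Hoveyda–Grubbs catalyst [RuCl2(H2IMes)(=CH-C6H4-2-O-i-Pr)] (5 mol%), 27 (3 equiv), CH2Cl2, 40 °C
Reagents that add atoms: none
Why: Olefin cross-metathesis between the unhindered allyl group and an excess of the allylically branched partner gives the (E)-C10=C11 alkene under thermodynamic control with loss of ethene; the trisubstituted enoate is inert, and neither C12 nor C5 is touched under these neutral conditions.

Step 20
Reactants: 28 the side-chain epoxy alcohol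
Product: 29 6-(tert-butoxy)-6-oxohexyl (2E)-3-methyl-4-[(4S)-1-{(2E,4R,5S)-4-methyl-5-[(triethylsilyl)oxy]hex-2-en-1-yl}-5-oxo-3,7-dioxabicyclo[4.1.0]heptan-4-yl]but-2-enoate
Conditions: Dess–Martin periodinane, pyridine, CH2Cl2, 0 °C → rt
Reagents that add atoms: none
Why: Dess–Martin oxidation of the only free alcohol gives the 7,8-epoxy 6-ketone under buffered, non-enolising conditions, so C5 (again α to a ketone) keeps its configuration.

Step 21
Reactants: 29 the 7,8-epoxy 6-ketone
Product: 31 6,7-diketothiomarinolic acid C6 (target), via 7,8-dihydroxy 6-ketone 30 (not isolated)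
Conditions: TFA/CH2Cl2/H2O (10:10:1), 0 °C → rt
Reagents that add atoms: none
Why: Acid-mediated epoxy ketone → diosphenol isomerisation: the oxirane opens at the tertiary C8 and the 8-oxygen is lost together with the C7 hydrogen, leaving the enol on C7 conjugated to the C6 ketone (the change used for diosphenol and 4-hydroxy-enone steroid syntheses); the same acid removes the TES ether and the tert-butyl ester, no base is present, and no stereocentre is formed.

## Compound list

1 | methyl 4-bromofuran-2-carboxylate | COC(=O)c1cc(Br)co1 | starting material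
2 | 2-allyl-4,4,5,5-tetramethyl-1,3,2-dioxaborolane | C=CCB1OC(C)(C)C(C)(C)O1 | starting material
3 | methyl 4-allylfuran-2-carboxylate | COC(=O)c1cc(CC=C)co1 | intermediate
4 | ethyl acetate | CCOC(C)=O | starting material
5 | ethyl 3-(4-allylfuran-2-yl)-3-oxopropanoate | CCOC(=O)CC(=O)c1cc(CC=C)co1 | intermediate
6 | ethyl (3S)-3-(4-allylfuran-2-yl)-3-hydroxypropanoate | CCOC(=O)C[C@H](O)c1cc(CC=C)co1 | intermediate
7 | ethyl (3S)-3-(4-allylfuran-2-yl)-3-[(tert-butyldimethylsilyl)oxy]propanoate | CCOC(=O)C[C@H](O[Si](C)(C)C(C)(C)C)c1cc(CC=C)co1 | intermediate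
8 | (3S)-3-(4-allylfuran-2-yl)-3-[(tert-butyldimethylsilyl)oxy]propanoic acid | OC(=O)C[C@H](O[Si](C)(C)C(C)(C)C)c1cc(CC=C)co1 | intermediate
9 | Meldrum's acid (2,2-dimethyl-1,3-dioxane-4,6-dione) | CC1(C)OC(=O)CC(=O)O1 | starting material
10 | tert-butyl 6-hydroxyhexanoate | CC(C)(C)OC(=O)CCCCCO | starting material
11 | 3-{[6-(tert-butoxy)-6-oxohexyl]oxy}-3-oxopropanoic acid | OC(=O)CC(=O)OCCCCCC(=O)OC(C)(C)C | intermediate
12 | (3S)-3-(4-allylfuran-2-yl)-3-[(tert-butyldimethylsilyl)oxy]-1-(imidazol-1-yl)propan-1-one (acyl imidazolide, not isolated) | O=C(C[C@H](O[Si](C)(C)C(C)(C)C)c1cc(CC=C)co1)n1ccnc1 | intermediate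
13 | 2-acylmalonic half ester of 8 and 11 (not isolated) | OC(=O)C(C(=O)C[C@H](O[Si](C)(C)C(C)(C)C)c1cc(CC=C)co1)C(=O)OCCCCCC(=O)OC(C)(C)C | intermediate
14 | 6-(tert-butoxy)-6-oxohexyl (5S)-5-(4-allylfuran-2-yl)-5-[(tert-butyldimethylsilyl)oxy]-3-oxopentanoate | CC(C)(C)OC(=O)CCCCCOC(=O)CC(=O)C[C@H](O[Si](C)(C)C(C)(C)C)c1cc(CC=C)co1 | intermediate
15 | 6-(tert-butoxy)-6-oxohexyl (2Z,5S)-5-(4-allylfuran-2-yl)-5-[(tert-butyldimethylsilyl)oxy]-3-[(diethoxyphosphoryl)oxy]pent-2-enoate | CCOP(=O)(OCC)O/C(C[C@H](O[Si](C)(C)C(C)(C)C)c1cc(CC=C)co1)=C\C(=O)OCCCCCC(=O)OC(C)(C)C | intermediate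
16 | 6-(tert-butoxy)-6-oxohexyl (2E,5S)-5-(4-allylfuran-2-yl)-5-[(tert-butyldimethylsilyl)oxy]-3-methylpent-2-enoate | C/C(=C\C(=O)OCCCCCC(=O)OC(C)(C)C)C[C@H](O[Si](C)(C)C(C)(C)C)c1cc(CC=C)co1 | intermediate
17 | 6-(tert-butoxy)-6-oxohexyl (2E,5S)-5-(4-allylfuran-2-yl)-5-hydroxy-3-methylpent-2-enoate | C/C(=C\C(=O)OCCCCCC(=O)OC(C)(C)C)C[C@H](O)c1cc(CC=C)co1 | intermediate
18 | 6-(tert-butoxy)-6-oxohexyl (2E,5S,7Z)-8-formyl-5-hydroxy-3-methyl-6-oxoundeca-2,7,10-trienoate (ring-opened enedione, not isolated) | C/C(=C\C(=O)OCCCCCC(=O)OC(C)(C)C)C[C@H](O)C(=O)/C=C(/CC=C)C=O | intermediate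
19 | 6-(tert-butoxy)-6-oxohexyl (2E)-4-[(2S)-5-allyl-6-hydroxy-3-oxo-3,6-dihydro-2H-pyran-2-yl]-3-methylbut-2-enoate (anomers) | C/C(=C\C(=O)OCCCCCC(=O)OC(C)(C)C)C[C@@H]1OC(O)C(CC=C)=CC1=O | intermediate
20 | 6-(tert-butoxy)-6-oxohexyl (2E)-4-[(2S)-5-allyl-3-oxo-3,6-dihydro-2H-pyran-2-yl]-3-methylbut-2-enoate | C/C(=C\C(=O)OCCCCCC(=O)OC(C)(C)C)C[C@@H]1OCC(CC=C)=CC1=O | intermediate
21 | 6-(tert-butoxy)-6-oxohexyl (2E)-4-[(2S)-5-allyl-3-hydroxy-3,6-dihydro-2H-pyran-2-yl]-3-methylbut-2-enoate (C6 epimers) | C/C(=C\C(=O)OCCCCCC(=O)OC(C)(C)C)C[C@@H]1OCC(CC=C)=CC1O | intermediate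
22 | 6-(tert-butoxy)-6-oxohexyl (2E)-4-[(4S)-1-allyl-5-hydroxy-3,7-dioxabicyclo[4.1.0]heptan-4-yl]-3-methylbut-2-enoate (epoxide syn to OH) | C/C(=C\C(=O)OCCCCCC(=O)OC(C)(C)C)C[C@@H]1OCC2(CC=C)OC2C1O | intermediate
23 | ethyl (3S)-3-hydroxybutanoate | CCOC(=O)C[C@H](C)O | starting material
24 | ethyl (2S,3S)-3-hydroxy-2-methylbutanoate | CCOC(=O)[C@@H](C)[C@H](C)O | intermediate
25 | ethyl (2S,3S)-2-methyl-3-[(triethylsilyl)oxy]butanoate | CCOC(=O)[C@@H](C)[C@H](C)O[Si](CC)(CC)CC | intermediate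
26 | (2S,3S)-2-methyl-3-[(triethylsilyl)oxy]butanal | O=C[C@@H](C)[C@H](C)O[Si](CC)(CC)CC | intermediate
27 | triethyl{[(2S,3R)-3-methylpent-4-en-2-yl]oxy}silane | C=C[C@@H](C)[C@H](C)O[Si](CC)(CC)CC | intermediate
28 | 6-(tert-butoxy)-6-oxohexyl (2E)-4-[(4S)-5-hydroxy-1-{(2E,4R,5S)-4-methyl-5-[(triethylsilyl)oxy]hex-2-en-1-yl}-3,7-dioxabicyclo[4.1.0]heptan-4-yl]-3-methylbut-2-enoate | C/C(=C\C(=O)OCCCCCC(=O)OC(C)(C)C)C[C@@H]1OCC2(C/C=C/[C@@H](C)[C@H](C)O[Si](CC)(CC)CC)OC2C1O | intermediate
29 | 6-(tert-butoxy)-6-oxohexyl (2E)-3-methyl-4-[(4S)-1-{(2E,4R,5S)-4-methyl-5-[(triethylsilyl)oxy]hex-2-en-1-yl}-5-oxo-3,7-dioxabicyclo[4.1.0]heptan-4-yl]but-2-enoate | C/C(=C\C(=O)OCCCCCC(=O)OC(C)(C)C)C[C@@H]1OCC2(C/C=C/[C@@H](C)[C@H](C)O[Si](CC)(CC)CC)OC2C1=O | intermediate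
30 | 6-{[(2E)-4-[(2S)-4,5-dihydroxy-5-[(2E,4R,5S)-5-hydroxy-4-methylhex-2-en-1-yl]-3-oxotetrahydro-2H-pyran-2-yl]-3-methylbut-2-enoyl]oxy}hexanoic acid (7,8-dihydroxy 6-ketone, not isolated) | C/C(=C\C(=O)OCCCCCC(=O)O)C[C@@H]1OCC(O)(C/C=C/[C@@H](C)[C@H](C)O)C(O)C1=O | intermediate
31 | 6,7-diketothiomarinolic acid C6 | C/C(=C\C(=O)OCCCCCC(=O)O)C[C@@H]1OCC(C/C=C/[C@@H](C)[C@H](C)O)=C(O)C1=O | target

## Totals and weak points

Total step count: 21. Longest linear sequence: 16 steps (steps 1–5, 7–14, 19–21).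

The three steps most likely to fail:

**Step 21 (acid cascade to the diosphenol).** The opening may stall at the keto diol, divert to ring-contracted or diene by-products, or erode C5 through enolisation. The wrong enol (C5=C6) can only arise through the free 6,7-dione, which is why base is kept out of the end game. The fallback sets out from 20 and comes back at 31. Copper hydride 1,4-reduction of enone 20 ([(Ph3P)CuH]6 5 mol%, PhMe2SiH, toluene, rt) gives the C6 dimethylphenylsilyl enol ether F1, with the double bond fixed between C6 and C7. Rubottom oxidation (dimethyldioxirane, acetone, −40 °C, then citric acid in MeOH) gives the 7-hydroxy 6-ketone F2. Cross-metathesis with 27 as in step 19 gives the side-chain ketol F3. Dess–Martin oxidation with pyridine gives the 6,7-dione, which enolises to the protected diosphenol F4; the direction of enolisation has to be checked by NMR, which is why this is only the fallback. TFA/CH2Cl2/H2O at 0 °C then frees the alcohol and the acid to give 31.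

**Step 19 (cross-metathesis).** Homodimerisation of 22, sluggish reaction of the branched partner or E/Z mixtures are possible. The fallback sets out from 22 and 25 and comes back at 28. Johnson–Lemieux cleavage of the terminal alkene of 22 (OsO4 cat., NaIO4, 2,6-lutidine, dioxane/H2O) gives the epoxy aldehyde F5, used at once. Ester 25 is reduced with i-Bu2AlH (2.2 equiv) to the primary alcohol F6, converted by Mitsunobu reaction with 1-phenyl-1H-tetrazole-5-thiol (PPh3, diisopropyl azodicarboxylate) to the tetrazolyl sulfide F7 and oxidised (mCPBA, NaHCO3) to the tetrazolyl sulfone F8. Julia–Kocienski olefination of F5 with the anion of F8 (KN(SiMe3)2, DME, −60 °C, one extra equivalent for the free hydroxyl) forms the (E)-C10=C11 bond and gives 28.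

**Step 12 (reductive removal of the anomeric hydroxyl).** The electron-poor oxocarbenium ion forms reluctantly, and forcing it risks the tert-butyl ester and the enone. The fallback sets out from 19 and comes back at 21. Luche reduction of the ketone of 19 (NaBH4, CeCl3·7H2O, MeOH, −78 °C) is done first and gives the lactol allylic alcohol F9. Its anomeric hydroxyl now ionises to an allylic oxocarbenium ion under Et3SiH/BF3·OEt2 in CH2Cl2 at −78 °C, and hydride delivery at C16 gives 21 directly, without TFA and without passing through enone 20.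

## Further compounds

F1 | step 21 | 6-(tert-butoxy)-6-oxohexyl (2E)-4-[(2S)-5-allyl-3-[dimethyl(phenyl)silyl]oxy-5,6-dihydro-2H-pyran-2-yl]-3-methylbut-2-enoate | C/C(=C\C(=O)OCCCCCC(=O)OC(C)(C)C)C[C@@H]1OCC(CC=C)C=C1O[Si](C)(C)c1ccccc1
F2 | step 21 | 6-(tert-butoxy)-6-oxohexyl (2E)-4-[(2S)-5-allyl-4-hydroxy-3-oxotetrahydro-2H-pyran-2-yl]-3-methylbut-2-enoate | C/C(=C\C(=O)OCCCCCC(=O)OC(C)(C)C)C[C@@H]1OCC(CC=C)C(O)C1=O
F3 | step 21 | 6-(tert-butoxy)-6-oxohexyl (2E)-4-[(2S)-4-hydroxy-5-{(2E,4R,5S)-4-methyl-5-[(triethylsilyl)oxy]hex-2-en-1-yl}-3-oxotetrahydro-2H-pyran-2-yl]-3-methylbut-2-enoate | C/C(=C\C(=O)OCCCCCC(=O)OC(C)(C)C)C[C@@H]1OCC(C/C=C/[C@@H](C)[C@H](C)O[Si](CC)(CC)CC)C(O)C1=O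
F4 | step 21 | 6-(tert-butoxy)-6-oxohexyl (2E)-4-[(2S)-4-hydroxy-5-{(2E,4R,5S)-4-methyl-5-[(triethylsilyl)oxy]hex-2-en-1-yl}-3-oxo-3,6-dihydro-2H-pyran-2-yl]-3-methylbut-2-enoate | C/C(=C\C(=O)OCCCCCC(=O)OC(C)(C)C)C[C@@H]1OCC(C/C=C/[C@@H](C)[C@H](C)O[Si](CC)(CC)CC)=C(O)C1=O
F5 | step 19 | 6-(tert-butoxy)-6-oxohexyl (2E)-4-[(4S)-5-hydroxy-1-(2-oxoethyl)-3,7-dioxabicyclo[4.1.0]heptan-4-yl]-3-methylbut-2-enoate | C/C(=C\C(=O)OCCCCCC(=O)OC(C)(C)C)C[C@@H]1OCC2(CC=O)OC2C1O
F6 | step 19 | (2R,3S)-2-methyl-3-[(triethylsilyl)oxy]butan-1-ol | OC[C@@H](C)[C@H](C)O[Si](CC)(CC)CC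
F7 | step 19 | 5-({(2S,3S)-2-methyl-3-[(triethylsilyl)oxy]butyl}sulfanyl)-1-phenyl-1H-tetrazole | c1ccccc1-n1nnnc1SC[C@@H](C)[C@H](C)O[Si](CC)(CC)CC
F8 | step 19 | 5-({(2S,3S)-2-methyl-3-[(triethylsilyl)oxy]butyl}sulfonyl)-1-phenyl-1H-tetrazole | O=S(=O)(C[C@@H](C)[C@H](C)O[Si](CC)(CC)CC)c1nnnn1-c1ccccc1
F9 | step 12 | 6-(tert-butoxy)-6-oxohexyl (2E)-4-[(2S)-5-allyl-3,6-dihydroxy-3,6-dihydro-2H-pyran-2-yl]-3-methylbut-2-enoate | C/C(=C\C(=O)OCCCCCC(=O)OC(C)(C)C)C[C@@H]1OC(O)C(CC=C)=CC1O
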